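In Wednesday's flask the trap is to read the height of Q as progress: it stands at 9.0 % at 2.00 h, yet at 28.4 % at 2.50 h, after a portion.

| flask | Q | Z | X | E | remark | time |
|---|---|---|---|---|---|---|
| Wednesday's | 0.020 M (in portions, 4) | 0.95 equiv | 0.40 mM | 1 mM | the very flask that is asked about, followed so far; portions every 2.0 h |  |
| flask | 0.020 M (in portions, 4) | 0.950 equiv | 0.400 mM | 1.00 mM | the portions of Q follow each other after 2.0 h, the first at the start | 8.0 h |

- Wednesday's (time / h: Q / %, D / %, L / %): 0.200: 21.3, 1.1, 2.7; 0.667: 16.3, 2.5, 6.8; 1.00: 14.3, 1.4, 9.2; 2.00: 9.0, 2.6, 14.4; 2.50: 28.4, 1.6, 20.6; 3.00: 23.0, 2.3, 24.8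

(scatter of a reading: 0.5 percentage points)

- the numbers in the tables scatter with a standard deviation of 0.5 percentage points
- a reading at the moment of an addition is taken just before it
- percentages count the whole charge, also what has not yet gone in

1. the species in which most of what was charged as Q, at 8.0 h sits (Q / D / L)
2. the largest share itself, whichever of these holds it, in percent of the Q charged

Look instead at how fast Q falls. Over the first interval of Wednesday's flask Z, reckoned as below, moves from 92.3 % to 80.6 % of the Q charged, so take Q as falling by a steady factor per hour, the pseudo-first-order picture. So take the natural-log fall of Q over one interval and divide it by Z, as a fraction of the Q charged, reckoned as its charge less L. This exposure 1.11 comes from the first interval.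

Is one number enough? From 2.50 h to 3.00 h, with less Z, you read 1.17, close to it, so carry the first.

Now extend L at its pace over the whole interval from 1.00 h to 3.00 h. That gives L 48.2 % and Z 46.8 % at 6.00 h. Q after the last portion is about 49.8 %, close to Z. For equal amounts, the interval divides Z by one plus exposure times Z, leaving 30.8 %. I reckon L at 64.2 %, ahead of Q at 33.8 %.

The forecast says L at 65 %, on the ground that “L follows second-order kinetics”.

The flask gives L at 59.9 %. Z left is 32 % of its own charge, or 30.1 % of the Q charged, near my 30.8 %. L and Z together fall short of the Z charge by 5 percentage points, and G stands at 5.00 % of the Q charged.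

    Q + Z ⇌ L (K = 560 L mol⁻¹, k = 0.00850 L mol⁻¹ s⁻¹)
    Q + X → D (k = 0.410 L mol⁻¹ s⁻¹)
    Z + E → G (k = 0.210 L mol⁻¹ s⁻¹)

In the neighbour flask with Q at 0.0080 M, equivalents and interval held, the exposure scales with the charge to 0.443, so a portion of Q facing the whole charge of Z keeps 65.7 % over an interval, and I expect most of that flask's Q to stay unbound. That neighbour flask gives Q at 56.2 %, more than L at 38.8 %.

The data were generated by integration with made-up constants; scatter was added.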